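All runs are calculated with made-up constants; noise was put on by code.

I count the catalyst first and reckon the rate afterwards.

| flask | left-handed substrate | right-handed substrate | partner | free catalyst | racemization catalyst | impurity | remark | time |
|---|---|---|---|---|---|---|---|---|
| south-west | 0.15 M | 0.15 M | 0.33 M (fed, over 6.0 h) | 0.30 mM | 0.30 mM | 0.21 mM | the very flask that is asked about, followed so far |  |
| flask | 0.15 M | 0.15 M | 0.330 M (fed, over 6.0 h) | 0.30 mM | 0.30 mM | 0.21 mM |  | 40 h |

south-west run (percent of the left-handed substrate and right-handed substrate together charged)

| time / h | left-handed product / % | right-handed product / % |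
|---|---|---|
| 0.417 | 0 | 0 |
| 1.33 | 2 | 0 |
| 2.50 | 4 | 0 |
| 3.00 | 12 | 3 |
| 5.00 | 21 | 0 |
| 6.00 | 27 | 2 |
| 8.00 | 40 | 4 |

(each reading ± 2 percentage points)

- free catalyst is single-handed; left-handed substrate and right-handed substrate are mirror images of each other, charged as a racemate, each of them at the stated concentration
- steps that have been proposed: partner + free catalyst + left-handed substrate -> free catalyst + left-handed product; partner + free catalyst + right-handed substrate -> free catalyst + right-handed product; left-handed substrate + racemization catalyst <-> right-handed substrate + racemization catalyst; free catalyst + impurity -> spent catalyst; 2 free catalyst <-> resting dimer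
- an excess is the difference of the two amounts in percent of their sum
- an excess is below zero if the other one leads

* left-handed product and right-handed product together, in percent of the left-handed substrate and right-handed substrate charged together, at 40 h
* excess of left-handed product over right-handed product in the product at 40 h
* whether the exchange between left-handed substrate and right-handed substrate keeps pace with the reaction: how far the product's excess at 40 h gets from its value without exchange to its value with instant exchange (above 80 % keeps pace, below 20 % hardly takes part, else lags behind)

1. Each impurity takes one free catalyst for good, so I carry the live surplus, catalyst charged minus impurity charged: 0.0900 mM, or 30.0 % of the charge. Objection: the resting dimer holds some too. But that stays inside the surplus, and a rate read after the feed already includes it.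

2. At 8.00 h, left-handed product reads 80.0 % of its own charge, yet total product still grows by 0.0225 M h⁻¹ after 6.00 h. I read that as exchange keeping up and pool both substrates as [S]. With mean [S] of 0.191 M and mean [partner] of 0.221 M, the reading gives 0.536 M⁻¹ h⁻¹ for this surplus.

3. First estimate: pseudo-first-order, with [partner] frozen at 0.198 M and [S] starting from 0.168 M. That gives 98.1 %. Objection: this yield leaves [partner] at 0.0356 M, far below the frozen value.

4. Better: substrate is the limiting reagent, and [partner] stays 0.0300 M above [S]. Integrating leaves [S] at 0.0309 M, so the yield is 89.7 %.

5. The product ratio at 8.00 h, read as a selectivity factor, is 10.0. With pooled substrate, the excess is that ratio minus one over the ratio plus one: 81.8 %. Objection: the right-handed reading carries 2 percentage points, and exchange is finite. I commit to a little under that, and to keeping pace.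

The forecast gives 86 % (72 % to 96 %), 78 % (64 % to 88 %) and keeps pace, and says “the impurity probably removes much of the catalyst at the start”. My yield stands above its figure, inside its range.

The flask gives 87.6 % and 80.9 %, and it keeps pace, at 92 % of the way.

    partner + free catalyst + left-handed substrate → free catalyst + left-handed product (k = 210 M⁻² min⁻¹)
    partner + free catalyst + right-handed substrate → free catalyst + right-handed product (k = 18.0 M⁻² min⁻¹)
    left-handed substrate + racemization catalyst ⇌ right-handed substrate + racemization catalyst, rate k3*[racemization catalyst]*[left-handed substrate] forward; the back reaction follows from the equilibrium constant (k = 15.0 M⁻¹ min⁻¹)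
    free catalyst + impurity → spent catalyst (k = 6300 M⁻¹ min⁻¹)
    2 free catalyst ⇌ resting dimer (K = 1900 M⁻¹, k = 66.0 M⁻¹ min⁻¹)

In this flask at 40.0 h, spent catalyst stands at 70.0 % of the charge, free catalyst at 23.6 % and resting dimer at 6.37 %, so the last two hold the surplus of 30.0 %. A neighbouring flask is charged with 1.2 × 10⁻⁴ M of free catalyst, and the same subtraction gives −0.0900 mM, a surplus below zero. It predicts no working catalyst and 42.9 % of the impurity unused. That flask gives a yield of 0 %, with spent catalyst at 100 %, free catalyst at 0 % and impurity at 42.9 % of its charge.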